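The synthesis rests on cutting the C1–C10 bond of ring A (labdane numbering), so ring B is made first with all other stereocentres in place. The key step exploits the quaternary, methyl-bearing ring-fusion carbon C10 next to an unfunctionalised C1 methylene: hydrogen-atom transfer to an exocyclic C10=C20 methylene on ring B gives the tertiary C10 radical, which closes ring A by 6-exo addition to a C1 N-sulfonylhydrazone; loss of sulfinate and N2 then leaves C1 as CH2. One operation thus creates the C20 methyl, the quaternary centre and the trans ring fusion. The precursor is a 2-methylenecyclohexane whose C5 side chain carries the quaternary C4 acid and the C1 hydrazone.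

Key step: step 10

Assumption: labdane numbering (C1–C20) is used for all intermediates, and 2-chloroethyl trifluoromethanesulfonate is taken as a commercial reagent (otherwise it is made from 2-chloroethanol and Tf2O).

Step 1
Reactants: 1 methyl 3-oxocyclohex-1-ene-1-carboxylate
Product: 4 methyl (1R,2S)-2-(2-chloroethyl)-3-oxocyclohexane-1-carboxylate, via silyl enol ether 2 (not isolated), via lithium enolate 3 (not isolated)
Conditions: Cu(OAc)2 (5 mol%), (R)-DTBM-SEGPHOS (5 mol%), (EtO)2MeSiH, toluene, 0 °C; then MeLi (1.0 equiv), THF, −78 °C; then ClCH2CH2OTf, −78 to −20 °C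
Reagents that add atoms: 2-chloroethyl trifluoromethanesulfonate, ClCCOS(=O)(=O)C(F)(F)F
Why: CuH-catalysed asymmetric conjugate reduction should deliver hydride to C8 under ligand control (either ligand antipode is available, so the sense can be matched to 8R) and give the C9=C10 silyl enol ether regiospecifically; MeLi attacks silicon to free the lithium enolate, which is C-alkylated by the primary triflate anti to the C8 ester, setting the trans C8/C9 relationship.

Step 2
Reactants: 4 methyl (1R,2S)-2-(2-chloroethyl)-3-oxocyclohexane-1-carboxylate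
Product: 5 methyl (1R,2S,4S)-2-(2-chloroethyl)-4-(2-methoxy-2-oxoethyl)-3-oxocyclohexane-1-carboxylate
Conditions: LiN(iPr)2, THF, −78 °C; BrCH2CO2Me, −78 to −40 °C; then TsOH (cat.), toluene, 50 °C
Reagents that add atoms: methyl bromoacetate, COC(=O)CBr
Why: Kinetic deprotonation by the hindered amide base occurs at the unsubstituted α'-carbon C5 and the enolate is alkylated by the reactive α-bromo ester while the primary chloride stays inert at low temperature; acid-catalysed enolisation then equilibrates C5 to the all-equatorial 2,6-cis ketone (thermodynamic control, acid being used because base could cyclise the γ-chloro ketone).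

Step 3
Reactants: 5 methyl (1R,2S,4S)-2-(2-chloroethyl)-4-(2-methoxy-2-oxoethyl)-3-oxocyclohexane-1-carboxylate
Product: 7 methyl (3aS,6R,7S,7aR)-7-(2-chloroethyl)-2-oxo-7a-[(trimethylsilyl)methyl]octahydro-1-benzofuran-6-carboxylate, via magnesium alkoxide 6 (not isolated)
Conditions: Me3SiCH2MgCl, CeCl3, THF, −78 °C to rt
Reagents that add atoms: (trimethylsilyl)methylmagnesium chloride, C[Si](C)(C)C[Mg]Cl
Why: The Peterson-type organometallic should add chemoselectively to the ketone from the equatorial direction, and the axial tertiary alkoxide, cis to the C5 acetate arm, should lactonise by intramolecular transesterification faster than it displaces the chloride, giving the cis-fused γ-lactone whose β-silyl carboxylate is stable until fluoride is added.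

Step 4
Reactants: 7 methyl (3aS,6R,7S,7aR)-7-(2-chloroethyl)-2-oxo-7a-[(trimethylsilyl)methyl]octahydro-1-benzofuran-6-carboxylate
Product: 8 methyl (3aS,6R,7S,7aR)-7-(2-chloroethyl)-3-methyl-2-oxo-7a-[(trimethylsilyl)methyl]octahydro-1-benzofuran-6-carboxylate (C3 epimers)
Conditions: LiN(iPr)2, THF, −78 °C; MeI, −78 °C
Reagents that add atoms: iodomethane, CI
Why: Enolate alkylation at the lactone α-CH2, which is more acidic than the tertiary C8–H of the acyclic ester; the C4 configuration formed here is irrelevant because C4 is re-enolised in step 5.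

Step 5
Reactants: 8 methyl (3aS,6R,7S,7aR)-7-(2-chloroethyl)-3-methyl-2-oxo-7a-[(trimethylsilyl)methyl]octahydro-1-benzofuran-6-carboxylate
Product: 9 methyl (3S,3aS,6R,7S,7aS)-7-(2-chloroethyl)-3-methyl-2-oxo-3-(prop-2-yn-1-yl)-7a-[(trimethylsilyl)methyl]octahydro-1-benzofuran-6-carboxylate
Conditions: LiN(iPr)2, THF, −78 °C; propargyl bromide, −78 to −30 °C
Reagents that add atoms: propargyl bromide, C#CCBr
Why: Alkylation of the α-methyl enolate of the cis-fused bicyclic lactone, in which H5 lies in the enolate plane (allylic strain) so that the C6 methylene of ring B blocks one face, should occur from the convex face syn to H5, placing propargyl (C3) and methyl (C18) on the quaternary C4 as required (4S relative to 5R, substrate-controlled 1,2-induction).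

Step 6
Reactants: 10 3-bromooxolan-2-one; 11 benzenethiol
Product: 12 3-(phenylsulfanyl)oxolan-2-one
Conditions: Et3N, CH2Cl2, 0 °C to rt
Reagents that add atoms: none
Why: SN2 displacement of the activated α-bromide by the thiolate.

Step 7
Reactants: 9 methyl (3S,3aS,6R,7S,7aS)-7-(2-chloroethyl)-3-methyl-2-oxo-3-(prop-2-yn-1-yl)-7a-[(trimethylsilyl)methyl]octahydro-1-benzofuran-6-carboxylate; 12 3-(phenylsulfanyl)oxolan-2-one
Product: 13 methyl (3S,3aS,6R,7S,7aS)-3-methyl-2-oxo-7-{2-[2-oxo-3-(phenylsulfanyl)oxolan-3-yl]ethyl}-3-(prop-2-yn-1-yl)-7a-[(trimethylsilyl)methyl]octahydro-1-benzofuran-6-carboxylate (epimers at the sulfur-bearing carbon)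
Conditions: 12, KN(SiMe3)2, THF, −78 °C; then 9, NaI (cat.), DMPU, 45 °C
Reagents that add atoms: none
Why: C-alkylation of the sulfur-stabilised lactone enolate by the primary chloride with iodide catalysis (Finkelstein activation) is the standard entry to α-alkyl butenolides; this weak base deprotonates neither the alkyne nor the ester, the quaternary lactone is not enolisable, and the new sulfur-bearing centre is destroyed in step 12.

Step 8
Reactants: 13 methyl (3S,3aS,6R,7S,7aS)-3-methyl-2-oxo-7-{2-[2-oxo-3-(phenylsulfanyl)oxolan-3-yl]ethyl}-3-(prop-2-yn-1-yl)-7a-[(trimethylsilyl)methyl]octahydro-1-benzofuran-6-carboxylate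
Product: 15 methyl (3S,3aS,6R,7S,7aS)-3-methyl-2-oxo-7-{2-[2-oxo-3-(phenylsulfanyl)oxolan-3-yl]ethyl}-3-(3-oxopropyl)-7a-[(trimethylsilyl)methyl]octahydro-1-benzofuran-6-carboxylate, via alkenylborane 14 (not isolated)
Conditions: Cy2BH, THF, 0 °C; then Me3NO·2H2O, 40 °C
Reagents that add atoms: trimethylamine N-oxide, C[N+](C)(C)[O-]
Why: Anti-Markovnikov hydroboration of the terminal alkyne with the hindered dialkylborane and oxidation of the alkenylborane with the amine oxide, which spares the sulfide, should give the C1 aldehyde while esters and lactones stay untouched.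

Step 9
Reactants: 15 methyl (3S,3aS,6R,7S,7aS)-3-methyl-2-oxo-7-{2-[2-oxo-3-(phenylsulfanyl)oxolan-3-yl]ethyl}-3-(3-oxopropyl)-7a-[(trimethylsilyl)methyl]octahydro-1-benzofuran-6-carboxylate
Product: 17 (2S)-2-[(1R,3S,4R)-4-(methoxycarbonyl)-2-methylidene-3-{2-[2-oxo-3-(phenylsulfanyl)oxolan-3-yl]ethyl}cyclohexyl]-2-methyl-5-[2-(4-methylbenzenesulfonyl)hydrazinylidene]pentanoic acid, via lactone hydrazone 16 (not isolated)
Conditions: TsNHNH2, THF, rt; then Bu4NF, THF, 0 °C to rt; aq. HCl work-up
Reagents that add atoms: p-toluenesulfonyl hydrazide, Cc1ccc(cc1)S(=O)(=O)NN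
Why: Condensation gives the N-tosylhydrazone, and fluoride attack on silicon then triggers the Peterson-type β-elimination of the tertiary carboxylate (the fragmentation by which 2-(trimethylsilyl)ethyl esters are cleaved), unveiling regiospecifically the exocyclic C10=C20 methylene and the free C19 acid.

Step 10
Reactants: 17 (2S)-2-[(1R,3S,4R)-4-(methoxycarbonyl)-2-methylidene-3-{2-[2-oxo-3-(phenylsulfanyl)oxolan-3-yl]ethyl}cyclohexyl]-2-methyl-5-[2-(4-methylbenzenesulfonyl)hydrazinylidene]pentanoic acid
Product: 19 (1S,4aR,5S,6R,8aR)-6-(methoxycarbonyl)-1,4a-dimethyl-5-{2-[2-oxo-3-(phenylsulfanyl)oxolan-3-yl]ethyl}decahydronaphthalene-1-carboxylic acid, via cyclic sulfonylhydrazide 18 (not isolated)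
Conditions: Fe(acac)3 (50 mol%), PhSiH3, EtOH/THF, 40 °C; then NaOAc, EtOH, 80 °C
Reagents that add atoms: none
Why: An iron hydride formed from Fe(acac)3 and PhSiH3 transfers a hydrogen atom to the CH2 terminus of the only alkene, the 1,1-disubstituted C10=C20, creating the C20 methyl and a tertiary C10 radical that adds to C1 of the electrophilic N-sulfonylhydrazone; the hydrazinyl radical is reduced to hydrazide 18, and NaOAc with heat then expels sulfinate to give a monoalkyl diazene that loses N2, leaving C1 as CH2. The closest known reactions are the iron-mediated HAT reductive coupling of unactivated olefins with sulfonylhydrazones (hydromethylation type) and HAT-triggered alkene–hydrazone cyclisations, followed by the sulfonylhydrazide-to-alkane denitrogenation familiar from tosylhydrazone reductions. Ring A closes in the 6-exo-trig mode. The new C10 centre is set by C5 and the fixed C4: with ring B in the chair that keeps its C5, C8 and C9 substituents equatorial, the chair-like transition state leading to the trans fusion keeps C6 equatorial on the forming ring and the CO2H axial, whereas the cis alternative must place C6 axial and the C4 methyl syn-axial to the developing C20 methyl. The step needs cyclisation to outrun reduction of the tertiary radical, which the gem-disubstituted C4 (Thorpe–Ingold compression) and the polarity-matched intramolecular acceptor should secure, and site-selective HAT, which is secured because no other alkene is present.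

Step 11
Reactants: 19 (1S,4aR,5S,6R,8aR)-6-(methoxycarbonyl)-1,4a-dimethyl-5-{2-[2-oxo-3-(phenylsulfanyl)oxolan-3-yl]ethyl}decahydronaphthalene-1-carboxylic acid
Product: 21 (1S,4aR,5S,6R,8aR)-1,4a-dimethyl-5-{2-[2-oxo-3-(phenylsulfanyl)oxolan-3-yl]ethyl}decahydronaphthalene-1,6-dicarboxylic acid, via trilithium hydroxy tricarboxylate 20 (not isolated)
Conditions: LiOH, THF/MeOH/H2O, 50 °C; then aq. HCl to pH 2
Reagents that add atoms: lithium hydroxide, [Li+].[OH-]
Why: Saponification of the equatorial secondary methyl ester; the phenylthio lactone opens to the hydroxy carboxylate and re-closes on acidification, and C8 is already in its thermodynamically preferred equatorial configuration.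

Step 12
Reactants: 21 (1S,4aR,5S,6R,8aR)-1,4a-dimethyl-5-{2-[2-oxo-3-(phenylsulfanyl)oxolan-3-yl]ethyl}decahydronaphthalene-1,6-dicarboxylic acid
Product: 23 (1S,4aR,5S,6R,8aR)-1,4a-dimethyl-5-[2-(2-oxo-2,5-dihydrofuran-3-yl)ethyl]decahydronaphthalene-1,6-dicarboxylic acid, via sulfoxide 22 (not isolated)
Conditions: mCPBA (1.0 equiv), CH2Cl2, −78 to 0 °C; then toluene, CaCO3, 100 °C
Reagents that add atoms: none
Why: Sulfide oxidation followed by thermal syn-elimination of benzenesulfenic acid towards the ring methylene (sulfoxide pyrolysis, as in α-phenylthio lactone routes to butenolides) should give the endocyclic C13=C14 butenolide under neutral conditions that tolerate both free acids.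

Compound list
1 | methyl 3-oxocyclohex-1-ene-1-carboxylate | COC(=O)C1=CC(=O)CCC1 | starting material
2 | methyl (1R)-3-{[diethoxy(methyl)silyl]oxy}cyclohex-2-ene-1-carboxylate | CCO[Si](C)(OCC)OC1=C[C@H](C(=O)OC)CCC1 | intermediate
3 | lithium (3R)-3-(methoxycarbonyl)cyclohex-1-en-1-olate | [Li]OC1=C[C@H](C(=O)OC)CCC1 | intermediate
4 | methyl (1R,2S)-2-(2-chloroethyl)-3-oxocyclohexane-1-carboxylate | O=C1CCC[C@@H](C(=O)OC)[C@@H]1CCCl | intermediate
5 | methyl (1R,2S,4S)-2-(2-chloroethyl)-4-(2-methoxy-2-oxoethyl)-3-oxocyclohexane-1-carboxylate | O=C1[C@H](CC(=O)OC)CC[C@@H](C(=O)OC)[C@@H]1CCCl | intermediate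
6 | chloromagnesium alkoxide of methyl (1R,2S,3R,4S)-2-(2-chloroethyl)-3-hydroxy-4-(2-methoxy-2-oxoethyl)-3-[(trimethylsilyl)methyl]cyclohexane-1-carboxylate | COC(=O)C[C@@H]1CC[C@@H](C(=O)OC)[C@H](CCCl)[C@]1(C[Si](C)(C)C)O[Mg]Cl | intermediate
7 | methyl (3aS,6R,7S,7aR)-7-(2-chloroethyl)-2-oxo-7a-[(trimethylsilyl)methyl]octahydro-1-benzofuran-6-carboxylate (cis-fused γ-lactone) | O=C1C[C@@H]2CC[C@@H](C(=O)OC)[C@H](CCCl)[C@]2(C[Si](C)(C)C)O1 | intermediate
8 | methyl (3aS,6R,7S,7aR)-7-(2-chloroethyl)-3-methyl-2-oxo-7a-[(trimethylsilyl)methyl]octahydro-1-benzofuran-6-carboxylate (C3 epimers) | O=C1C(C)[C@@H]2CC[C@@H](C(=O)OC)[C@H](CCCl)[C@]2(C[Si](C)(C)C)O1 | intermediate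
9 | methyl (3S,3aS,6R,7S,7aS)-7-(2-chloroethyl)-3-methyl-2-oxo-3-(prop-2-yn-1-yl)-7a-[(trimethylsilyl)methyl]octahydro-1-benzofuran-6-carboxylate | O=C1[C@@](C)(CC#C)[C@@H]2CC[C@@H](C(=O)OC)[C@H](CCCl)[C@]2(C[Si](C)(C)C)O1 | intermediate
10 | 3-bromooxolan-2-one (α-bromo-γ-butyrolactone, racemic) | BrC1CCOC1=O | starting material
11 | benzenethiol | Sc1ccccc1 | starting material
12 | 3-(phenylsulfanyl)oxolan-2-one (racemic) | O=C1OCCC1Sc1ccccc1 | intermediate
13 | methyl (3S,3aS,6R,7S,7aS)-3-methyl-2-oxo-7-{2-[2-oxo-3-(phenylsulfanyl)oxolan-3-yl]ethyl}-3-(prop-2-yn-1-yl)-7a-[(trimethylsilyl)methyl]octahydro-1-benzofuran-6-carboxylate (epimers at the sulfur-bearing carbon) | O=C1[C@@](C)(CC#C)[C@@H]2CC[C@@H](C(=O)OC)[C@H](CCC3(Sc4ccccc4)CCOC3=O)[C@]2(C[Si](C)(C)C)O1 | intermediate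
14 | 3-[(2E)-3-(dicyclohexylboranyl)prop-2-en-1-yl] analogue of 13 (alkenylborane) | O=C1[C@@](C)(C/C=C/B(C3CCCCC3)C3CCCCC3)[C@@H]2CC[C@@H](C(=O)OC)[C@H](CCC3(Sc4ccccc4)CCOC3=O)[C@]2(C[Si](C)(C)C)O1 | intermediate
15 | methyl (3S,3aS,6R,7S,7aS)-3-methyl-2-oxo-7-{2-[2-oxo-3-(phenylsulfanyl)oxolan-3-yl]ethyl}-3-(3-oxopropyl)-7a-[(trimethylsilyl)methyl]octahydro-1-benzofuran-6-carboxylate | O=C1[C@@](C)(CCC=O)[C@@H]2CC[C@@H](C(=O)OC)[C@H](CCC3(Sc4ccccc4)CCOC3=O)[C@]2(C[Si](C)(C)C)O1 | intermediate
16 | N-(4-methylbenzenesulfonyl)hydrazone of aldehyde 15 | O=C1[C@@](C)(CCC=NNS(=O)(=O)c3ccc(C)cc3)[C@@H]2CC[C@@H](C(=O)OC)[C@H](CCC3(Sc4ccccc4)CCOC3=O)[C@]2(C[Si](C)(C)C)O1 | intermediate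
17 | (2S)-2-[(1R,3S,4R)-4-(methoxycarbonyl)-2-methylidene-3-{2-[2-oxo-3-(phenylsulfanyl)oxolan-3-yl]ethyl}cyclohexyl]-2-methyl-5-[2-(4-methylbenzenesulfonyl)hydrazinylidene]pentanoic acid | C=C1[C@H]([C@@](C)(C(=O)O)CCC=NNS(=O)(=O)c2ccc(C)cc2)CC[C@@H](C(=O)OC)[C@@H]1CCC3(Sc4ccccc4)CCOC3=O | intermediate
18 | C1-[2-(4-methylbenzenesulfonyl)hydrazinyl] derivative of 19 (labdane C1, either epimer) | C[C@]12C(NNS(=O)(=O)c3ccc(C)cc3)CC[C@](C)(C(=O)O)[C@@H]1CC[C@@H](C(=O)OC)[C@@H]2CCC1(Sc2ccccc2)CCOC1=O | intermediate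
19 | (1S,4aR,5S,6R,8aR)-6-(methoxycarbonyl)-1,4a-dimethyl-5-{2-[2-oxo-3-(phenylsulfanyl)oxolan-3-yl]ethyl}decahydronaphthalene-1-carboxylic acid | C[C@]12CCC[C@](C)(C(=O)O)[C@@H]1CC[C@@H](C(=O)OC)[C@@H]2CCC1(Sc2ccccc2)CCOC1=O | intermediate
20 | trilithium salt of the lactone-opened hydroxy triacid derived from 19 | [Li+].[Li+].[Li+].C[C@]12CCC[C@](C)(C(=O)[O-])[C@@H]1CC[C@@H](C(=O)[O-])[C@@H]2CCC(CCO)(Sc1ccccc1)C(=O)[O-] | intermediate
21 | (1S,4aR,5S,6R,8aR)-1,4a-dimethyl-5-{2-[2-oxo-3-(phenylsulfanyl)oxolan-3-yl]ethyl}decahydronaphthalene-1,6-dicarboxylic acid | C[C@]12CCC[C@](C)(C(=O)O)[C@@H]1CC[C@@H](C(=O)O)[C@@H]2CCC1(Sc2ccccc2)CCOC1=O | intermediate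
22 | S-oxide (sulfoxide) of 21 | C[C@]12CCC[C@](C)(C(=O)O)[C@@H]1CC[C@@H](C(=O)O)[C@@H]2CCC1(S(=O)c2ccccc2)CCOC1=O | intermediate
23 | (1S,4aR,5S,6R,8aR)-1,4a-dimethyl-5-[2-(2-oxo-2,5-dihydrofuran-3-yl)ethyl]decahydronaphthalene-1,6-dicarboxylic acid | C[C@]12CCC[C@](C)(C(=O)O)[C@@H]1CC[C@@H](C(=O)O)[C@@H]2CCC1=CCOC1=O | target

Total step count: 12. Longest linear sequence: 11 steps (steps 1–5 and 7–12).

Steps most likely to fail

Step 10. The tertiary C10 radical may be reduced by a second hydrogen atom before it cyclises (net hydrogenation of the methylene), the ring may close through the cis-fused transition state, or the hydrazide may resist denitrogenation. The fallback closes the same bond by a polar, proton-initiated cation–olefin cyclisation; it sets out from 13 and comes back at 19. Ruthenium-catalysed trans-hydrosilylation of the terminal alkyne of 13 ([RuCl2(p-cymene)]2, Et3SiH) would give the (Z)-vinylsilane lactone F1. Bu4NF would open the β-silyl lactone to the methylene acid vinylsilane F2, the triethylsilyl alkene surviving. SnCl4 in CH2Cl2 at −78 °C, acting with the carboxylic acid as a Brønsted acid, would protonate C20; the tertiary C10 cation (in reversible equilibrium with its C19 lactone) would be captured at C1 by ipso attack of the vinylsilane from the face opposite the C19 carboxyl, giving the trans-fused 1,2-dehydro acid F3. Diimide (TsNHNH2, NaOAc, DME, reflux) would saturate C1=C2 without touching the sulfide and give 19.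

Step 5. The propargyl group may enter from the face syn to C6, pushed there by the angular CH2SiMe3 group, which would invert C4. The fallback inverts the order of the two alkylations so that the same facial bias installs the methyl group last; it sets out from 7 and comes back at 9. LiN(iPr)2 and propargyl bromide would convert 7 into the mono-propargyl lactone F4, and LiN(iPr)2 and MeI would then deliver 9.

Step 1. The conjugate reduction may give insufficient enantioselectivity or competing carbonyl reduction, MeLi may attack the ester, or the triflate may O-alkylate the enolate. The fallback is a chiral-pool route on stoichiometric enolate chemistry; it draws on no intermediate of the route but replaces compound 1 by commercial (R)-cyclohex-3-ene-1-carboxylic acid F5, and it comes back at 5. Iodolactonisation (I2, KI, NaHCO3) would give the iodolactone F6 and elimination with DBU the unsaturated lactone F7. Methanolysis (K2CO3, MeOH) would give the cis hydroxy ester F8, and MnO2 would oxidise it to the enone F9. Kinetic α'-deprotonation (LiN(iPr)2) and alkylation with ClCH2CH2OTf anti to the ester would give the chloroethyl enone F10. Conjugate reduction with LiBH(s-Bu)3, alkylation of the resulting regiodefined C5 enolate with BrCH2CO2Me and acid equilibration would give 5.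

Further compounds
F1 | step 10 | 3-[(2Z)-3-(triethylsilyl)prop-2-en-1-yl] analogue of 13 ((Z)-vinylsilane lactone) | O=C1[C@@](C)(C/C=C\[Si](CC)(CC)CC)[C@@H]2CC[C@@H](C(=O)OC)[C@H](CCC3(Sc4ccccc4)CCOC3=O)[C@]2(C[Si](C)(C)C)O1
F2 | step 10 | (2S,4Z)-2-[(1R,3S,4R)-4-(methoxycarbonyl)-2-methylidene-3-{2-[2-oxo-3-(phenylsulfanyl)oxolan-3-yl]ethyl}cyclohexyl]-2-methyl-5-(triethylsilyl)pent-4-enoic acid | C=C1[C@H]([C@@](C)(C(=O)O)C/C=C\[Si](CC)(CC)CC)CC[C@@H](C(=O)OC)[C@@H]1CCC3(Sc4ccccc4)CCOC3=O
F3 | step 10 | 1,2-didehydro analogue of 19 (labdane C1=C2, trans-fused) | C[C@]12C=CC[C@](C)(C(=O)O)[C@@H]1CC[C@@H](C(=O)OC)[C@@H]2CCC1(Sc2ccccc2)CCOC1=O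
F4 | step 5 | methyl (3aS,6R,7S,7aR)-7-(2-chloroethyl)-2-oxo-3-(prop-2-yn-1-yl)-7a-[(trimethylsilyl)methyl]octahydro-1-benzofuran-6-carboxylate (C3 epimers) | O=C1C(CC#C)[C@@H]2CC[C@@H](C(=O)OC)[C@H](CCCl)[C@]2(C[Si](C)(C)C)O1
F5 | step 1 | (R)-cyclohex-3-ene-1-carboxylic acid (commercial) | OC(=O)[C@H]1CC=CCC1
F6 | step 1 | (1R,4R,5R)-4-iodo-6-oxabicyclo[3.2.1]octan-7-one | O=C1O[C@@H]2C[C@H]1CC[C@H]2I
F7 | step 1 | (1R,5R)-6-oxabicyclo[3.2.1]oct-3-en-7-one | O=C1O[C@@H]2C[C@H]1CC=C2
F8 | step 1 | methyl (1R,5R)-5-hydroxycyclohex-3-ene-1-carboxylate (cis) | COC(=O)[C@H]1C[C@@H](O)C=CC1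
F9 | step 1 | methyl (1R)-5-oxocyclohex-3-ene-1-carboxylate | COC(=O)[C@H]1CC(=O)C=CC1
F10 | step 1 | methyl (1R,2S)-2-(2-chloroethyl)-3-oxocyclohex-4-ene-1-carboxylate | O=C1C=CC[C@@H](C(=O)OC)[C@@H]1CCCl
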